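- Time the substrate first.

in all of them: substrate 0.78 M; initiator 16 mM

|  | reagent | remark | time |
|---|---|---|---|
| delta | 0.088 M | run made earlier |  |
| beta | 1.5 M | run made earlier |  |
| Tuesday's | 2.50 M |  | 3.0 min |
| Saturday's | 0.200 M |  | 3.0 min |
| Friday's | 0.400 M |  | 3.0 min |
| Thursday's | 0.624 M |  | 3.0 min |
| Sunday's | 0.300 M |  | 3.0 min |
| Monday's | 0.150 M |  | 3.0 min |

| run | time / s | target / % | substrate / % |
|---|---|---|---|
| delta | 10.0 | 5.4 | 65.0 |
| delta | 12.0 | 5.6 | 61.1 |
| delta | 15.0 | 6.2 | 55.5 |
| delta | 25.0 | 7.1 | 42.4 |
| delta | 40.0 | 7.6 | 32.2 |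
| delta | 60.0 | 8.3 | 24.2 |
| delta | 90.0 | 7.8 | 17.3 |
| beta | 12.0 | 38.3 | 39.7 |
| beta | 25.0 | 46.3 | 22.5 |
| beta | 40.0 | 50.0 | 14.0 |
| beta | 50.0 | 50.4 | 11.0 |
| beta | 60.0 | 51.3 | 7.8 |
| beta | 80.0 | 50.7 | 5.0 |
| beta | 90.0 | 50.0 | 3.4 |

(standard deviation of a reading: 0.3 percentage points)

- all flasks from highest to lowest amount of target, in percent of the substrate charged, at 3.0 min (Tuesday's / Saturday's / Friday's / Thursday's / Sunday's / Monday's)
- the same order at 10 s (Tuesday's / Saturday's / Friday's / Thursday's / Sunday's / Monday's)
- the amount of target, in percent of the substrate charged of the flask you put first, at 3.0 min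
- the amount of target, in percent of the substrate charged of the flask you put last, at 3.0 min

- percent here means substrate units held: one ended chains or homo dimer counts as two
- the earlier runs were read with a standard deviation of 0.3 percentage points
- steps that have been proposed: initiator -> 2 initiating radical; substrate + initiating radical -> capped initiator + first chain carrier; reagent + first chain carrier <-> target + second chain carrier; substrate + second chain carrier -> by-product + first chain carrier; first chain carrier -> ended carrier; 2 first chain carrier -> ended chains; 2 substrate -> homo dimer; target <-> isomer of the product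

- Fastest rung, the burst: beta already holds 74.7% of its peak reading by 12.0 s, so target appears early, and your plate should sample early too.
- Next rung, the substrate: if pairs of substrate react, the rate goes with [substrate] squared, and integrating makes the reciprocal of the fraction left rise in a straight line with time.
- Delta's first and last readings give the substrate clock, the second-order half-life in which [substrate] falls to half its charge: 18.9 s.
- The line holds up in delta: it gives 32.1% at 40.0 s, and the reading there is 32.2%.
- Beta holds less substrate at 90.0 s than delta, 3.4% against 17.3%, so keep this clock for flasks with little reagent.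
- Slowest rung, the sag: beta's target readings fall from 51.3% at 60.0 s to 50.0% at 90.0 s, a net decay time of about 1170 s, far longer than the clock.
- My own reckoning: Monday's, the asked flask nearest delta in reagent, keeps 9.48% of its substrate at 3.0 min.
- The forecast gives Tuesday's > Thursday's > Friday's > Sunday's > Saturday's > Monday's at 3.0 min and Tuesday's > Thursday's > Friday's > Sunday's > Saturday's > Monday's at 10 s, with 54% on top and 11% at the bottom, holding that “The order stays monotonic in reagent at both times.”
- The flasks give Tuesday's > Thursday's > Friday's > Sunday's > Saturday's > Monday's at 3.0 min and Tuesday's > Thursday's > Friday's > Sunday's > Saturday's > Monday's at 10 s, with 51.9% in Tuesday's and 12.1% in Monday's.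

    initiator → 2 initiating radical (k = 0.00138 s⁻¹)
    substrate + initiating radical → capped initiator + first chain carrier (k = 1.92 × 10⁶ M⁻¹ s⁻¹)
    reagent + first chain carrier ⇌ target + second chain carrier (K = 1.10, k = 2.92 × 10⁵ M⁻¹ s⁻¹)
    substrate + second chain carrier → by-product + first chain carrier (k = 27900 M⁻¹ s⁻¹)
    first chain carrier → ended carrier (k = 24.6 s⁻¹)
    2 first chain carrier → ended chains (k = 2.20 × 10⁸ M⁻¹ s⁻¹)
    2 substrate → homo dimer (k = 0.0293 M⁻¹ s⁻¹)
    target ⇌ isomer of the product (K = 0.570, k = 0.00532 s⁻¹)

- Monday's holds 8.72% substrate at 3.0 min, against the clock's 9.48%, and at 0.249 min the half-life of substrate by the chain step is 2.1 min, longer than the clock's 18.9 s. At 3.0 min in Monday's, the homo dimer path uses substrate 4.4 times as fast as that chain step. In the neighbour of Monday's with 0.26 M of reagent, the same clock gives 9.48%, and that flask holds 7.13%.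

(The readings were generated by integration for substances that don't exist, noise included.)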